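**Retrosynthetic overview**
The strategy rests on the central benzene ring, which carries oxygen at C1, C3 and C5: a free OH at C1 and, at C3 and C5, two ether oxygens each bound to C1 of a 2,4,6-trioxygenated phenyl ring. A 3-oxycyclobutenone and a 1-oxyalkyne deliver exactly this all-meta pattern on benzannulation.
Disconnections: sixfold O-demethylation; central ring to 3-(2,4,6-trimethoxyphenoxy)cyclobutenone plus 2,4,6-trimethoxyphenoxyacetylene; cyclobutenone to the same alkyne plus dichloroketene; alkyne to a dichlorovinyl ether from 2,4,6-trimethoxyphenol and trichloroethylene; phenol to 2,4,6-trimethoxybenzaldehyde.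
Both diaryl ether C–O bonds are therefore made on non-aromatic carbon, and no aryl C–O coupling is used.
Ring order: the outer arenes are bought, the four-membered ring is made by [2+2] cycloaddition, and the central benzene ring is made last.
Key step: step 7

Assumption: the target is achiral, and the free heptaphenol is taken to be air-sensitive, so the last step and its work-up are run under argon.

**Step 1**
Reactants: 1 2,4,6-trimethoxybenzaldehyde
Product: 2 2,4,6-trimethoxyphenyl formate
Conditions: mCPBA (1.3 equiv), CH2Cl2, 0 °C → rt
Reagents that add atoms: mCPBA (3-chloroperoxybenzoic acid), OOC(=O)c1cccc(Cl)c1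
Why: Baeyer–Villiger (Dakin-type) oxidation, in which the very electron-rich 2,4,6-trimethoxyphenyl group should migrate to oxygen in preference to hydride, giving the aryl formate and not the benzoic acid.

**Step 2**
Reactants: 2 2,4,6-trimethoxyphenyl formate
Product: 3 2,4,6-trimethoxyphenol
Conditions: K2CO3 (catalytic), MeOH, rt, argon
Reagents that add atoms: none
Why: Base-catalysed transesterification of an activated aryl formate, which should release the phenol and volatile methyl formate at room temperature, with argon protecting the oxidisable phenol.

**Step 3**
Reactants: 3 2,4,6-trimethoxyphenol; 4 trichloroethylene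
Product: 6 (E)-1,2-dichlorovinyl 2,4,6-trimethoxyphenyl ether, via potassium phenoxide 5 (not isolated)
Conditions: KH (1.2 equiv), THF, 0 °C; then 4 (1.3 equiv), −40 °C → rt
Reagents that add atoms: none
Why: Net vinylic substitution by elimination–addition: base removes HCl from trichloroethylene to give dichloroacetylene in the flask, phenoxide 5 adds to it, and protonation anti to the incoming oxygen sets the E geometry of 6 (aryloxy group and vinylic hydrogen trans).

**Step 4**
Reactants: 6 (E)-1,2-dichlorovinyl 2,4,6-trimethoxyphenyl ether
Product: 9 2,4,6-trimethoxyphenoxyacetylene, via chloroalkynyl ether 7 (not isolated), via lithium acetylide 8 (not isolated)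
Conditions: n-BuLi (2.2 equiv), THF, −78 °C → −40 °C; then H2O, −78 °C → 0 °C
Reagents that add atoms: none
Why: Dichlorovinyl ether route to ynol ethers: the first equivalent of n-BuLi should effect dehydrochlorination to 7, the second should exchange chlorine for lithium to give 8, and protonation should release terminal alkyne 9, with the low temperature holding back ring lithiation between the methoxy groups and loss of aryloxide.

**Step 5**
Reactants: 9 2,4,6-trimethoxyphenoxyacetylene; 10 trichloroacetyl chloride
Product: 11 4,4-dichloro-3-(2,4,6-trimethoxyphenoxy)cyclobut-2-en-1-one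
Conditions: 10 (1.5 equiv, slow addition), Zn–Cu couple (2 equiv), Et2O–DME, 0 °C → rt
Reagents that add atoms: none
Why: Ketene–alkyne [2+2] cycloaddition: dichloroketene from zinc dechlorination of 10 should be attacked at its carbonyl carbon by the unsubstituted carbon of ynol ether 9, which places the aryloxy group at C3 and the CCl2 group at C4, while DME ties up ZnCl2 to spare the ynol ether and the electron-rich arene.

**Step 6**
Reactants: 11 4,4-dichloro-3-(2,4,6-trimethoxyphenoxy)cyclobut-2-en-1-one
Product: 12 3-(2,4,6-trimethoxyphenoxy)cyclobut-2-en-1-one
Conditions: Zn dust (4 equiv), AcOH, TMEDA, THF, 0 °C → rt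
Reagents that add atoms: none
Why: Reductive dehalogenation alpha to a ketone: zinc should remove both chlorines through zinc enolates that acetic acid protonates, the TMEDA–AcOH buffer suppressing chloride migration and acid cleavage of the vinylogous aryl ester, and the aprotic solvent preventing exchange of the aryloxy group by an alcohol.

**Step 7**
Reactants: 12 3-(2,4,6-trimethoxyphenoxy)cyclobut-2-en-1-one (1.0 equiv); 9 2,4,6-trimethoxyphenoxyacetylene (1.3 equiv)
Product: 17 3,5-bis(2,4,6-trimethoxyphenoxy)phenol, via vinylketene 13 (not isolated), via vinylcyclobutenone 14 (not isolated), via dienylketene 15 (not isolated), via cyclohexadienone 16 (not isolated)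
Conditions: PhMe, 120 °C, sealed tube, argon; then K2CO3 (catalytic), MeOH, rt
Reagents that add atoms: none
Why: Proposed new method: the closest known reaction type is the Danheiser benzannulation of cyclobutenones with alkoxy- or siloxyacetylenes, and its extension to a 3-aryloxycyclobutenone paired with an aryloxyacetylene is the untested part; mechanistically, heat should open 12 by four-electron electrocyclic cleavage of the C1–C4 bond to vinylketene 13, whose carbonyl carbon is attacked by the nucleophilic terminal carbon of 9 in a [2+2] cycloaddition that forms two C–C bonds and the transient four-membered ring of 14. Ring 14 should reopen by a second four-electron electrocyclic step to dienylketene 15, and the central six-membered ring is closed by thermal six-electron (disrotatory) electrocyclization between the ketene carbon and the terminal CH2 of 15, after which dienone 16 tautomerises to the aromatic phenol 17. The step needs 1,3,5- and not 1,2,4-regiochemistry, and the polarisation of the ynol ether secures it: its unsubstituted carbon bonds to the ketene carbon, so the alkyne oxygen ends meta to the new OH, while the oxygen at C3 of 12 is carried by connectivity to the other meta position. No stereocenter remains in 17; the sp3 carbon of 14 is transient and racemic, and an unproductive geometry of 15 can return through 14 because the ring opening is reversible. An aryloxy group has no beta hydrogen, so 9 cannot lose ketene by a retro-ene path at this temperature, and its two ortho methoxy groups shield the triple bond against oligomerisation. The closing catalytic K2CO3/MeOH treatment transesterifies any aryl ester formed when phenol 17 captures vinylketene 13, returning 17.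

**Step 8**
Reactants: 17 3,5-bis(2,4,6-trimethoxyphenoxy)phenol
Product: 18 3,5-bis(2,4,6-trihydroxyphenoxy)phenol (target)
Conditions: BBr3 (10 equiv), CH2Cl2, −78 °C → rt, argon; then H2O, 0 °C (degassed work-up)
Reagents that add atoms: none
Why: Lewis acid cleavage of aryl methyl ethers: BBr3 coordinates each methoxy oxygen and bromide attacks the methyl carbon, whereas the two diaryl ether oxygens carry no sp3 carbon and should survive, so hydrolysis on quench should release all seven phenols under exclusion of air.

**Compound list**
1 | 2,4,6-trimethoxybenzaldehyde | COc1cc(OC)c(C=O)c(OC)c1 | starting material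
2 | 2,4,6-trimethoxyphenyl formate | COc1cc(OC)c(OC=O)c(OC)c1 | intermediate
3 | 2,4,6-trimethoxyphenol | COc1cc(OC)c(O)c(OC)c1 | intermediate
4 | trichloroethylene | ClC=C(Cl)Cl | starting material
5 | potassium 2,4,6-trimethoxyphenoxide (formed in the flask) | COc1cc(OC)c([O-])c(OC)c1.[K+] | intermediate
6 | (E)-1,2-dichlorovinyl 2,4,6-trimethoxyphenyl ether, 2-[(E)-1,2-dichloroethenoxy]-1,3,5-trimethoxybenzene | COc1cc(OC)c(O/C(Cl)=C\Cl)c(OC)c1 | intermediate
7 | 2-(chloroethynyloxy)-1,3,5-trimethoxybenzene (formed in the flask) | COc1cc(OC)c(OC#CCl)c(OC)c1 | intermediate
8 | lithium (2,4,6-trimethoxyphenoxy)acetylide (formed in the flask) | [Li]C#COc1c(OC)cc(OC)cc1OC | intermediate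
9 | 2,4,6-trimethoxyphenoxyacetylene, 2-(ethynyloxy)-1,3,5-trimethoxybenzene | COc1cc(OC)c(OC#C)c(OC)c1 | intermediate
10 | trichloroacetyl chloride | ClC(Cl)(Cl)C(Cl)=O | starting material
11 | 4,4-dichloro-3-(2,4,6-trimethoxyphenoxy)cyclobut-2-en-1-one | O=C1C=C(Oc2c(OC)cc(OC)cc2OC)C1(Cl)Cl | intermediate
12 | 3-(2,4,6-trimethoxyphenoxy)cyclobut-2-en-1-one | O=C1C=C(Oc2c(OC)cc(OC)cc2OC)C1 | intermediate
13 | 3-(2,4,6-trimethoxyphenoxy)buta-1,3-dien-1-one, the vinylketene (formed in the flask) | O=C=CC(=C)Oc1c(OC)cc(OC)cc1OC | intermediate
14 | racemic 3-(2,4,6-trimethoxyphenoxy)-4-[1-(2,4,6-trimethoxyphenoxy)ethenyl]cyclobut-2-en-1-one (formed in the flask) | O=C1C=C(Oc2c(OC)cc(OC)cc2OC)C1C(=C)Oc1c(OC)cc(OC)cc1OC | intermediate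
15 | (3E)-3,5-bis(2,4,6-trimethoxyphenoxy)hexa-1,3,5-trien-1-one, the dienylketene with C2 and C5 cis across C3=C4 (formed in the flask) | O=C=C/C(Oc1c(OC)cc(OC)cc1OC)=C\C(=C)Oc1c(OC)cc(OC)cc1OC | intermediate
16 | 3,5-bis(2,4,6-trimethoxyphenoxy)cyclohexa-2,4-dien-1-one (formed in the flask) | O=C1C=C(Oc2c(OC)cc(OC)cc2OC)C=C(Oc2c(OC)cc(OC)cc2OC)C1 | intermediate
17 | 3,5-bis(2,4,6-trimethoxyphenoxy)phenol | Oc1cc(Oc2c(OC)cc(OC)cc2OC)cc(Oc2c(OC)cc(OC)cc2OC)c1 | intermediate
18 | 3,5-bis(2,4,6-trihydroxyphenoxy)phenol (CNP0253604.0) | Oc1cc(Oc2c(O)cc(O)cc2O)cc(Oc2c(O)cc(O)cc2O)c1 | target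

**Step count**
Total steps: 8. Longest linear sequence: 8 steps (1 → 2 → 3 → 6 → 9 → 11 → 12 → 17 → 18). Alkyne 9 is divided between steps 5 and 7.

**Steps most likely to fail**

1. Step 7 (carries the label). The vinylogous-ester resonance of 12 may slow the electrocyclic opening so much that thermal oligomerisation of 9, or capture of the ketene by the product phenol, outruns the cycloaddition. Irradiation of 12 to generate 13 at room temperature would be tried first, but that is only a change of conditions. The fallback uses known chemistry and sets out from phenol 3. A twofold Ullmann-type diaryl ether coupling of 3 with commercial 3,5-dibromoanisole (catalytic CuI and picolinic acid, K3PO4, DMSO, 110 °C) should give 1-methoxy-3,5-bis(2,4,6-trimethoxyphenoxy)benzene F1. BBr3 under the conditions of step 8 should then cleave all seven methyl ethers, so the fallback comes back to the route at target 18.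

2. Step 5. ZnCl2 and the acid chloride may trigger oligomerisation or hydration of the electron-rich ynol ether, or Friedel–Crafts acylation of the trimethoxyarene, and chloride may migrate in the product. The fallback sets out from 9. A [2+2] cycloaddition with ketene gas (H2C=C=O from a ketene generator, CH2Cl2 or MeCN, −20 °C → rt) is the known way from alkoxyacetylenes to 3-alkoxycyclobutenones and should give 12 directly. No chlorine is introduced, step 6 falls away, and the fallback comes back to the route at 12. It makes no new compound.

3. Step 4. The metallated vinyl ether may expel aryloxide in place of chloride, the ring may be lithiated between the methoxy groups, or the terminal ynol ether may oligomerise during isolation. The fallback sets out from formate 2. Dibromomethylenation of the formyl group (CBr4, PPh3, THF, 60 °C; Ramirez-type olefination as applied to formates) should give 2-(2,2-dibromoethenoxy)-1,3,5-trimethoxybenzene F2. n-BuLi (2.2 equiv, THF, −78 °C) should then give acetylide 8 by bromine–lithium exchange, Fritsch–Buttenberg–Wiechell 1,2-hydrogen shift and deprotonation. Water quench returns to the route at 9; steps 2 and 3 are bypassed.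

**Further compounds**
F1 | step 7 | 1-methoxy-3,5-bis(2,4,6-trimethoxyphenoxy)benzene | COc1cc(Oc2c(OC)cc(OC)cc2OC)cc(Oc2c(OC)cc(OC)cc2OC)c1
F0 | step 5 | none | none
F2 | step 4 | 2-(2,2-dibromoethenoxy)-1,3,5-trimethoxybenzene | COc1cc(OC)c(OC=C(Br)Br)c(OC)c1
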